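**Plan**

- Retrosynthesis: the heptaene is cut at C11=C12 and C11'=C12' (two Wittig olefinations joining two C15 allyl tributylphosphonium salts to the C10 trienedial), then at the sp–sp2 bonds C8–C9 and C6'–C7' (Sonogashira couplings), and last at the ring bonds C1–C6 and C2–C3 of the cyclohexadiene end (locants: carotenoid numbering, cyclohexadiene end unprimed, hydroxylated end primed).
- Enabling feature: in the 2,6,6-trimethylcyclohexa-1,3-diene ring the only two sp3 atoms, C1 (CMe2) and C2 (CH2), are neighbours, and each is bonded to one terminus (C6, C3) of the ring diene C3=C4–C5(CH3)=C6. This is the retron of an alkene/2-pyrone [4+2] cycloaddition followed by loss of CO2. C1–C2 is isobutylene; the diene is a 4-methyl-2-pyrone whose C3 ester (activating group) is later turned into alkyne carbon C7 and whose lactone bridge (temporary ring) leaves as CO2.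
- Forward order: pyrone, then the cyclohexadiene ring (step 2), then safranal, ethynyl diene, C15 ester, alcohol and salt A; separately the enol triflate of the chiral ketone plus the enynol gives C15 salt B; salt B + C10 dialdehyde gives a C25 aldehyde; salt A is added last to give the C40 skeleton; desilylation ends the route.
- Stereochemistry: C3' (R) comes from (4R,6R)-4-hydroxy-2,2,6-trimethylcyclohexanone and is never touched. 9E and 9'E come from an (E)-enol triflate and (E)-3-methylpent-2-en-4-yn-1-ol through stereoretentive couplings. 13E, 15E and 13'E come from the all-E dialdehyde. 11E and 11'E come from E-selective Wittig reactions of allyl tributylphosphonium ylides.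

Key step: step 2

Assumption: ketone 17, enynol 21 and the all-E C10 dialdehyde 25 are taken as purchasable carotenoid building blocks; all polyene steps are run under argon in dim light.

**Step 1**
Reactants: 1 diethyl 2-(propan-2-ylidene)propanedioate
Product: 3 ethyl 4-methyl-2-oxo-2H-pyran-3-carboxylate, via dienamine 2 (not isolated)
Conditions: DMF-DMA (1.5 equiv), neat, 110 °C; evaporate; then AcOH/H2O (4:1), 80 °C
Reagents that add atoms: N,N-dimethylformamide dimethyl acetal, COC(OC)N(C)C; water, O
Why: The vinylogously acidic γ-methyl of the alkylidene malonate should condense with the amide acetal (aminomethylenation), and acid hydrolysis of the push-pull dienamine should unmask an enolisable aldehyde that lactonises onto the ester that is necessarily cis to it, with loss of ethanol, to give the 2-pyrone (condensation/lactonisation).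

**Step 2**
Reactants: 3 ethyl 4-methyl-2-oxo-2H-pyran-3-carboxylate; 4 2-methylprop-1-ene (isobutylene)
Product: 6 ethyl 2,6,6-trimethylcyclohexa-1,3-diene-1-carboxylate (ethyl safranate), via bicyclic lactone 5 (not isolated)
Conditions: 4 (ca. 20 equiv), toluene, BHT (cat.), steel autoclave, 150 °C
Reagents that add atoms: none
Why: The 2-pyrone is an electron-poor cyclic diene (C3=C4–C5=C6, LUMO lowered by the lactone and the C3 ester) that should undergo an inverse-electron-demand, strongly asynchronous [4+2] cycloaddition with the nucleophilic 1,1-disubstituted alkene: the CH2 terminus bonds to the electrophilic C6 while the tertiary carbon, which carries the developing positive charge, bonds to C3, whose negative charge is stabilised by both carbonyl groups; the resulting 2-oxabicyclo[2.2.2]oct-5-en-3-one 5 then loses CO2 by retro-[4+2] at the reaction temperature. The closest known reaction type is the Diels–Alder/decarboxylation cascade of 3-alkoxycarbonyl-2-pyrones and coumalates with alkenes to give cyclohexa-1,3-dienes. The six-membered carbocycle is closed by an intermolecular [4+2] cycloaddition that makes both σ-bonds (C6–CH2 and C3–CMe2) in one suprafacial event, and the temporary lactone bridge is excised by cycloreversion. No stereocentre survives, because the two bridgehead centres of racemic 5 become sp2 on loss of CO2. The step needs regioselectivity (gem-dimethyl carbon next to the ester-bearing carbon), secured by the matched polarisation of the pyrone (C6 electrophilic, C3 anion-stabilising) and of isobutylene (CH2 nucleophilic, CMe2 cation-stabilising), and chemoselectivity against aromatisation or a second cycloaddition, secured by the quaternary carbon and by the hindered, electron-neutral character of diene 6.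

**Step 3**
Reactants: 6 ethyl 2,6,6-trimethylcyclohexa-1,3-diene-1-carboxylate
Product: 7 (2,6,6-trimethylcyclohexa-1,3-dien-1-yl)methanol
Conditions: DIBAL-H (2.5 equiv), CH2Cl2, −78 to 0 °C; Rochelle salt work-up
Reagents that add atoms: none
Why: Hydride 1,2-reduction of the conjugated ester by DIBAL-H should give the dienylic alcohol without touching the ring diene.

**Step 4**
Reactants: 7 (2,6,6-trimethylcyclohexa-1,3-dien-1-yl)methanol
Product: 8 2,6,6-trimethylcyclohexa-1,3-diene-1-carbaldehyde (safranal)
Conditions: activated MnO2 (excess), CH2Cl2, rt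
Reagents that add atoms: none
Why: MnO2 oxidation is selective for allylic alcohols and should stop at the conjugated aldehyde without moving the diene.

**Step 5**
Reactants: 8 2,6,6-trimethylcyclohexa-1,3-diene-1-carbaldehyde
Product: 9 1-ethynyl-2,6,6-trimethylcyclohexa-1,3-diene
Conditions: TMSCHN2, LDA, THF, −78 °C; add 8; −78 °C to rt; aqueous work-up
Reagents that add atoms: (trimethylsilyl)diazomethane, C[Si](C)(C)C=[N+]=[N-]
Why: Colvin rearrangement: the lithiated silyl diazomethane should add to the aldehyde, which has no α-hydrogen, then lose silanolate and N2, and a 1,2-hydrogen shift of the alkylidene carbene gives the terminal alkyne under aprotic conditions that avoid conjugate addition.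

**Step 6**
Reactants: 10 ethyl 3-oxobutanoate (ethyl acetoacetate)
Product: 12 ethyl (2E)-3-{[(trifluoromethyl)sulfonyl]oxy}but-2-enoate, via ammonium enolate 11 (not isolated)
Conditions: Tf2O, aq. Me4NOH, hexanes, 5–10 °C
Reagents that add atoms: trifluoromethanesulfonic anhydride, O=S(=O)(OS(=O)(=O)C(F)(F)F)C(F)(F)F
Why: Under biphasic Schotten–Baumann-type conditions the non-chelated ammonium enolate should adopt the geometry with O− anti to the ester, and O-triflation fixes it as the (E)-enol triflate (stereoselective enol triflate formation), which sets the later 9E geometry.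

**Step 7**
Reactants: 9 1-ethynyl-2,6,6-trimethylcyclohexa-1,3-diene; 12 ethyl (2E)-3-{[(trifluoromethyl)sulfonyl]oxy}but-2-enoate
Product: 13 ethyl (2E)-3-methyl-5-(2,6,6-trimethylcyclohexa-1,3-dien-1-yl)pent-2-en-4-ynoate
Conditions: PdCl2(PPh3)2 (cat.), CuI (cat.), Et3N, THF, rt, degassed
Reagents that add atoms: none
Why: Sonogashira coupling of the activated vinyl triflate should proceed at room temperature with retention of the alkene geometry, so the alkyne ends trans to the ester carbon (9E).

**Step 8**
Reactants: 13 ethyl (2E)-3-methyl-5-(2,6,6-trimethylcyclohexa-1,3-dien-1-yl)pent-2-en-4-ynoate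
Product: 14 (2E)-3-methyl-5-(2,6,6-trimethylcyclohexa-1,3-dien-1-yl)pent-2-en-4-yn-1-ol
Conditions: DIBAL-H (2.2 equiv), CH2Cl2, −78 °C; Rochelle salt work-up
Reagents that add atoms: none
Why: DIBAL-H 1,2-reduction of the enynoate at low temperature should give the allylic alcohol without hydroalumination of the alkyne or change of the alkene geometry.

**Step 9**
Reactants: 14 (2E)-3-methyl-5-(2,6,6-trimethylcyclohexa-1,3-dien-1-yl)pent-2-en-4-yn-1-ol
Product: 16 tributyl[(2E)-3-methyl-5-(2,6,6-trimethylcyclohexa-1,3-dien-1-yl)pent-2-en-4-yn-1-yl]phosphonium bromide, via allylic bromide 15 (not isolated)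
Conditions: CBr4, PPh3, CH2Cl2, −20 to 0 °C; filter through silica (pentane); then PBu3, EtOAc, rt
Reagents that add atoms: carbon tetrabromide, BrC(Br)(Br)Br; tributylphosphine, CCCCP(CCCC)CCCC
Why: Appel bromination under neutral conditions followed by SN2 quaternisation of tributylphosphine should give the primary allylic salt without allylic transposition or loss of the 9E geometry.

**Step 10**
Reactants: 17 (4R,6R)-4-hydroxy-2,2,6-trimethylcyclohexan-1-one
Product: 18 (4R,6R)-4-[(tert-butyldimethylsilyl)oxy]-2,2,6-trimethylcyclohexan-1-one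
Conditions: TBSCl, imidazole, DMF, rt
Reagents that add atoms: tert-butyldimethylsilyl chloride, CC(C)(C)[Si](C)(C)Cl
Why: Standard silylation of the secondary alcohol protects it from triflation and from the later basic steps and leaves the carbinol stereocentre untouched.

**Step 11**
Reactants: 18 (4R,6R)-4-[(tert-butyldimethylsilyl)oxy]-2,2,6-trimethylcyclohexan-1-one
Product: 20 (4R)-4-[(tert-butyldimethylsilyl)oxy]-2,6,6-trimethylcyclohex-1-en-1-yl trifluoromethanesulfonate, via potassium enolate 19 (not isolated)
Conditions: KHMDS, THF, −78 °C; then PhNTf2, −78 °C to rt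
Reagents that add atoms: N-phenylbis(trifluoromethanesulfonimide), O=S(=O)(N(c1ccccc1)S(=O)(=O)C(F)(F)F)C(F)(F)F
Why: The ketone has a single enolisable α-position (C2 is quaternary), so deprotonation and O-triflation should give only the tetrasubstituted enol triflate, erasing the C6 centre on purpose while the silyloxy carbon (γ to the carbonyl, no β-elimination path) keeps its R configuration.

**Step 12**
Reactants: 20 (4R)-4-[(tert-butyldimethylsilyl)oxy]-2,6,6-trimethylcyclohex-1-en-1-yl trifluoromethanesulfonate; 21 (2E)-3-methylpent-2-en-4-yn-1-ol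
Product: 22 (2E)-5-{(4R)-4-[(tert-butyldimethylsilyl)oxy]-2,6,6-trimethylcyclohex-1-en-1-yl}-3-methylpent-2-en-4-yn-1-ol
Conditions: Pd(PPh3)4 (cat.), CuI (cat.), iPr2NH, DMF, 45 °C, degassed
Reagents that add atoms: none
Why: Sonogashira coupling of a 2,6,6-trimethylcyclohexenyl triflate with a terminal enyne is well precedented and carries the pre-set (E)-alkene of 21 unchanged into the C15 unit (9'E).

**Step 13**
Reactants: 22 (2E)-5-{(4R)-4-[(tert-butyldimethylsilyl)oxy]-2,6,6-trimethylcyclohex-1-en-1-yl}-3-methylpent-2-en-4-yn-1-ol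
Product: 24 tributyl[(2E)-5-{(4R)-4-[(tert-butyldimethylsilyl)oxy]-2,6,6-trimethylcyclohex-1-en-1-yl}-3-methylpent-2-en-4-yn-1-yl]phosphonium bromide, via allylic bromide 23 (not isolated)
Conditions: CBr4, PPh3, CH2Cl2, −20 to 0 °C; filter through silica (pentane); then PBu3, EtOAc, rt
Reagents that add atoms: carbon tetrabromide, BrC(Br)(Br)Br; tributylphosphine, CCCCP(CCCC)CCCC
Why: Appel bromination and SN2 quaternisation as in step 9 are neutral enough to keep the silyl ether and the 9'E geometry.

**Step 14**
Reactants: 24 tributyl[(2E)-5-{(4R)-4-[(tert-butyldimethylsilyl)oxy]-2,6,6-trimethylcyclohex-1-en-1-yl}-3-methylpent-2-en-4-yn-1-yl]phosphonium bromide; 25 (2E,4E,6E)-2,7-dimethylocta-2,4,6-trienedial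
Product: 27 (2E,4E,6E,8E,10E)-13-{(4R)-4-[(tert-butyldimethylsilyl)oxy]-2,6,6-trimethylcyclohex-1-en-1-yl}-2,7,11-trimethyltrideca-2,4,6,8,10-pentaen-12-ynal, via ylide 26 (not isolated)
Conditions: 25 (3 equiv), NaOMe (1.1 equiv), CH2Cl2, 0 °C to rt
Reagents that add atoms: none
Why: Wittig olefination with an allylic trialkylphosphonium ylide should give the new C11'=C12' bond E-selectively, and excess dialdehyde together with the lower electrophilicity of the vinylogous aldehyde in the product should keep the reaction at mono-olefination.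

**Step 15**
Reactants: 27 (2E,4E,6E,8E,10E)-13-{(4R)-4-[(tert-butyldimethylsilyl)oxy]-2,6,6-trimethylcyclohex-1-en-1-yl}-2,7,11-trimethyltrideca-2,4,6,8,10-pentaen-12-ynal; 16 tributyl[(2E)-3-methyl-5-(2,6,6-trimethylcyclohexa-1,3-dien-1-yl)pent-2-en-4-yn-1-yl]phosphonium bromide
Product: 29 tert-butyldimethylsilyl ether of the target (all-E C40 diyne-heptaene with the silyloxy group on the R carbinol carbon), via ylide 28 (not isolated)
Conditions: NaOMe (1.2 equiv), CH2Cl2, 0 °C to rt, dark
Reagents that add atoms: none
Why: The second Wittig olefination with the allylic tributylphosphonium ylide should form C11=C12 E-selectively and complete the C40 chain, the other double bonds being carried in with fixed geometry.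

**Step 16**
Reactants: 29 tert-butyldimethylsilyl ether of the target
Product: 30 CNP0250213.1 (all-E C40 diyne-heptaene carrying a 2,6,6-trimethylcyclohexa-1,3-dien-1-yl end and a (4R)-4-hydroxy-2,6,6-trimethylcyclohex-1-en-1-yl end)
Conditions: TBAF, AcOH (1:1), THF, 0 °C to rt, dark
Reagents that add atoms: none
Why: Buffered fluoride desilylation cleaves the Si–O bond only, so the R carbinol centre and the polyene geometry should be retained.

**Compound list**

1 | diethyl 2-(propan-2-ylidene)propanedioate | CCOC(=O)C(=C(C)C)C(=O)OCC | starting material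
2 | diethyl 2-[(3E)-4-(dimethylamino)but-3-en-2-ylidene]propanedioate | CCOC(=O)C(C(=O)OCC)=C(C)/C=C/N(C)C | intermediate
3 | ethyl 4-methyl-2-oxo-2H-pyran-3-carboxylate | CCOC(=O)C1=C(C)C=COC1=O | intermediate
4 | 2-methylprop-1-ene (isobutylene) | CC(C)=C | starting material
5 | ethyl 5,8,8-trimethyl-3-oxo-2-oxabicyclo[2.2.2]oct-5-ene-4-carboxylate (racemic) | CCOC(=O)C12C(C)=CC(CC1(C)C)OC2=O | intermediate
6 | ethyl 2,6,6-trimethylcyclohexa-1,3-diene-1-carboxylate | CCOC(=O)C1=C(C)C=CCC1(C)C | intermediate
7 | (2,6,6-trimethylcyclohexa-1,3-dien-1-yl)methanol | OCC1=C(C)C=CCC1(C)C | intermediate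
8 | 2,6,6-trimethylcyclohexa-1,3-diene-1-carbaldehyde | O=CC1=C(C)C=CCC1(C)C | intermediate
9 | 1-ethynyl-2,6,6-trimethylcyclohexa-1,3-diene | C#CC1=C(C)C=CCC1(C)C | intermediate
10 | ethyl 3-oxobutanoate | CCOC(=O)CC(C)=O | starting material
11 | tetramethylammonium (E)-enolate of ethyl 3-oxobutanoate | CCOC(=O)/C=C(\C)[O-].C[N+](C)(C)C | intermediate
12 | ethyl (2E)-3-{[(trifluoromethyl)sulfonyl]oxy}but-2-enoate | CCOC(=O)/C=C(\C)OS(=O)(=O)C(F)(F)F | intermediate
13 | ethyl (2E)-3-methyl-5-(2,6,6-trimethylcyclohexa-1,3-dien-1-yl)pent-2-en-4-ynoate | CCOC(=O)/C=C(\C)C#CC1=C(C)C=CCC1(C)C | intermediate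
14 | (2E)-3-methyl-5-(2,6,6-trimethylcyclohexa-1,3-dien-1-yl)pent-2-en-4-yn-1-ol | OC/C=C(\C)C#CC1=C(C)C=CCC1(C)C | intermediate
15 | 1-[(3E)-5-bromo-3-methylpent-3-en-1-yn-1-yl]-2,6,6-trimethylcyclohexa-1,3-diene | BrC/C=C(\C)C#CC1=C(C)C=CCC1(C)C | intermediate
16 | tributyl[(2E)-3-methyl-5-(2,6,6-trimethylcyclohexa-1,3-dien-1-yl)pent-2-en-4-yn-1-yl]phosphonium bromide | CCCC[P+](CCCC)(CCCC)C/C=C(\C)C#CC1=C(C)C=CCC1(C)C.[Br-] | intermediate
17 | (4R,6R)-4-hydroxy-2,2,6-trimethylcyclohexan-1-one | C[C@@H]1C[C@@H](O)CC(C)(C)C1=O | starting material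
18 | (4R,6R)-4-[(tert-butyldimethylsilyl)oxy]-2,2,6-trimethylcyclohexan-1-one | C[C@@H]1C[C@@H](O[Si](C)(C)C(C)(C)C)CC(C)(C)C1=O | intermediate
19 | potassium (4R)-4-[(tert-butyldimethylsilyl)oxy]-2,6,6-trimethylcyclohex-1-en-1-olate | [K+].[O-]C1=C(C)C[C@@H](O[Si](C)(C)C(C)(C)C)CC1(C)C | intermediate
20 | (4R)-4-[(tert-butyldimethylsilyl)oxy]-2,6,6-trimethylcyclohex-1-en-1-yl trifluoromethanesulfonate | FC(F)(F)S(=O)(=O)OC1=C(C)C[C@@H](O[Si](C)(C)C(C)(C)C)CC1(C)C | intermediate
21 | (2E)-3-methylpent-2-en-4-yn-1-ol | C#C/C(C)=C/CO | starting material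
22 | (2E)-5-{(4R)-4-[(tert-butyldimethylsilyl)oxy]-2,6,6-trimethylcyclohex-1-en-1-yl}-3-methylpent-2-en-4-yn-1-ol | OC/C=C(\C)C#CC1=C(C)C[C@@H](O[Si](C)(C)C(C)(C)C)CC1(C)C | intermediate
23 | {[(1R)-4-[(3E)-5-bromo-3-methylpent-3-en-1-yn-1-yl]-3,5,5-trimethylcyclohex-3-en-1-yl]oxy}(tert-butyl)dimethylsilane | BrC/C=C(\C)C#CC1=C(C)C[C@@H](O[Si](C)(C)C(C)(C)C)CC1(C)C | intermediate
24 | tributyl[(2E)-5-{(4R)-4-[(tert-butyldimethylsilyl)oxy]-2,6,6-trimethylcyclohex-1-en-1-yl}-3-methylpent-2-en-4-yn-1-yl]phosphonium bromide | CCCC[P+](CCCC)(CCCC)C/C=C(\C)C#CC1=C(C)C[C@@H](O[Si](C)(C)C(C)(C)C)CC1(C)C.[Br-] | intermediate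
25 | (2E,4E,6E)-2,7-dimethylocta-2,4,6-trienedial | O=C/C(C)=C/C=C/C=C(C)/C=O | starting material
26 | tributylphosphonium ylide of salt 24 | CCCC[P+](CCCC)(CCCC)[CH-]/C=C(\C)C#CC1=C(C)C[C@@H](O[Si](C)(C)C(C)(C)C)CC1(C)C | intermediate
27 | (2E,4E,6E,8E,10E)-13-{(4R)-4-[(tert-butyldimethylsilyl)oxy]-2,6,6-trimethylcyclohex-1-en-1-yl}-2,7,11-trimethyltrideca-2,4,6,8,10-pentaen-12-ynal | O=C/C(C)=C/C=C/C=C(C)/C=C/C=C(\C)C#CC1=C(C)C[C@@H](O[Si](C)(C)C(C)(C)C)CC1(C)C | intermediate
28 | tributylphosphonium ylide of salt 16 | CCCC[P+](CCCC)(CCCC)[CH-]/C=C(\C)C#CC1=C(C)C=CCC1(C)C | intermediate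
29 | tert-butyldimethylsilyl ether of the target (all-E) | CC1=C(C#C/C(C)=C/C=C/C(C)=C/C=C/C=C(C)/C=C/C=C(\C)C#CC2=C(C)C[C@@H](O[Si](C)(C)C(C)(C)C)CC2(C)C)C(C)(C)CC=C1 | intermediate
30 | CNP0250213.1 | CC1=C(C#C/C(C)=C/C=C/C(C)=C/C=C/C=C(C)/C=C/C=C(\C)C#CC2=C(C)C[C@@H](O)CC2(C)C)C(C)(C)CC=C1 | target

**Step count**

Total: 16 steps. Longest linear sequence: 10 steps (steps 1, 2, 3, 4, 5, 7, 8, 9, 15, 16).

**Steps most likely to fail**

Step 2. The cycloaddition may be too slow because the C4 methyl and the C3 ester crowd the carbon that must bond to the tertiary alkene terminus. A stepwise zwitterionic course may also divert material into ene-type or ring-opened products, isobutylene may oligomerise, and some of the opposite regiochemistry may form. The fallback builds the same ring by classical condensation chemistry and sets out from 10. Acid-promoted Michael/aldol annulation of 10 with commercial 4-methylpent-3-en-2-one (BF3·OEt2) should give ethyl 2,6,6-trimethyl-4-oxocyclohex-2-ene-1-carboxylate F1. Reduction with NaBH4/CeCl3 in MeOH should give ethyl 4-hydroxy-2,6,6-trimethylcyclohex-2-ene-1-carboxylate F2. Acid-catalysed 1,4-dehydration (TsOH, toluene, reflux, water separator) should deliver the conjugated diene ester, where the fallback returns to the route at 6.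

Step 5. The basic diazo anion may deprotonate the dienal vinylogously (ring methyl or ring CH2) instead of adding to the hindered carbonyl, and the volatile alkyne may be lost on isolation. The fallback sets out from 8 and uses a two-stage homologation through a halogenated alkene. Dibromo-olefination (CBr4, PPh3, Zn, CH2Cl2) should give 1-(2,2-dibromoethenyl)-2,6,6-trimethylcyclohexa-1,3-diene F3. Treatment with n-BuLi (2.1 equiv, THF, −78 °C; Fritsch–Buttenberg–Wiechell rearrangement) and an aqueous quench should give the alkyne, returning to the route at 9, which is carried on as a solution (Corey–Fuchs sequence).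

Step 15. Geometric purity may erode, through incomplete E-selectivity at the new C11=C12 bond and through rotation about C9–C10 in the delocalised ylide. The latter gives a 9Z isomer that cannot be corrected by equilibration in the acetylenic series. The fallback changes the olefination manifold to a phosphonate carbanion under thermodynamic E control and sets out from 15. Michaelis–Becker reaction of 15 with sodium diethyl phosphite (THF, 0 °C) should give diethyl [(2E)-3-methyl-5-(2,6,6-trimethylcyclohexa-1,3-dien-1-yl)pent-2-en-4-yn-1-yl]phosphonate F4. Horner–Wadsworth–Emmons reaction of F4 with aldehyde 27 (NaHMDS, THF, −78 to 0 °C) should then give the silyl ether, returning to the route at 29.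

**Further compounds**

F1 | step 2 | ethyl 2,6,6-trimethyl-4-oxocyclohex-2-ene-1-carboxylate (racemic) | CCOC(=O)C1C(C)=CC(=O)CC1(C)C
F2 | step 2 | ethyl 4-hydroxy-2,6,6-trimethylcyclohex-2-ene-1-carboxylate (racemic mixture of diastereomers) | CCOC(=O)C1C(C)=CC(O)CC1(C)C
F3 | step 5 | 1-(2,2-dibromoethenyl)-2,6,6-trimethylcyclohexa-1,3-diene | BrC(Br)=CC1=C(C)C=CCC1(C)C
F4 | step 15 | diethyl [(2E)-3-methyl-5-(2,6,6-trimethylcyclohexa-1,3-dien-1-yl)pent-2-en-4-yn-1-yl]phosphonate | CCOP(=O)(OCC)C/C=C(\C)C#CC1=C(C)C=CCC1(C)C
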